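**Plan**
1. Structure as read (germacrane numbering: ring C1–C10, acrylate C11–C13, C14 = CH3 on C10, C15 = CH2OH on C4): a ten-membered carbocycle with a 4Z alkene, a 1β,10β-epoxide whose ring bonds are cis (so it comes from a 1(10)Z alkene), a trans 6α,12-γ-lactone, 3β-OAc and 8β-O-angelate; (1R,3S,6R,7R,8R,10S).
2. Enabling feature: the lactone oxygen on C6 is allylic to C4=C5, and the neighbouring C7 carries C11. Ring atoms C4–C7 are therefore the imprint of a 1,3-diene that took up C and O at one end. In the ten-membered ring this diene is (4Z,6E), and its E-C6=C7 bond is strained and open on one face only.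
3. Retrosynthetic cuts, in order: O15–Si, O8–angeloyl, epoxide O, O3–acetyl; then O–C6 and C11–C7 together (2-bromoacrylic acid + trienol 16); then C3–C4 (ring closure), C2=C3 and C3–O (homologation), C8–C9 (vinylogous aldol), C6=C7 (Wittig), C4–I (hydroalumination).
4. Forward: butynediol → C15–C4–C5–C6 iodoenal → dienal → dihydropyranone (a temporary ring that locks 1(10)Z) → open-chain aldehyde → carbocycle → γ-lactone → epoxide → angelate → free C15-OH.
5. Stereochemistry: C8 from the catalytic asymmetric vinylogous aldol; C3 from the ligand-controlled Cr addition; C6/C7 from suprafacial addition to the outer face of the E-alkene, with the face fixed by C8; C1/C10 from 8-OH-directed epoxidation; 4Z from trans-hydroalumination; the angelate Z alkene from angelic acid.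

Key step: step 13

Remark: for the chiral ligand of step 6, the enantiomer named is the one expected to give the drawn configuration, while the ligand of step 12 is defined as the enantiomer that gives 3S (both antipodes of each are available). Any minor enantiomer carried over from step 6 becomes a separable diastereomer in step 12.

**Step 1**
Reactants: 1 but-2-yne-1,4-diol
Product: 2 4-(tert-butyldimethylsilyloxy)but-2-yn-1-ol
Conditions: NaH (1 equiv), THF, 0 °C; TBSCl (1 equiv), rt
Reagents that add atoms: tert-butyldimethylsilyl chloride, CC(C)(C)[Si](C)(C)Cl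
Why: O-silylation of the monosodium alkoxide of a symmetrical diol should stop at the monoether and leaves one propargylic OH free to direct step 2.

**Step 2**
Reactants: 2 4-(tert-butyldimethylsilyloxy)but-2-yn-1-ol
Product: 4 (Z)-4-(tert-butyldimethylsilyloxy)-3-iodobut-2-en-1-ol, via cyclic vinylalanate 3 (not isolated)
Conditions: Red-Al, THF, 0 °C → rt; I2, THF, −78 °C
Reagents that add atoms: iodine, II; Red-Al, [Na+].COCCO[AlH2-]OCCOC (atoms kept only in 3)
Why: Hydroxyl-directed trans-hydroalumination of a propargylic alcohol places Al on the distal alkyne carbon C4 inside a five-membered chelate, and iodinolysis with retention gives I cis to C6 and C15 trans to C6, which is the later 4Z ring geometry.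

**Step 3**
Reactants: 4 (Z)-4-(tert-butyldimethylsilyloxy)-3-iodobut-2-en-1-ol
Product: 5 (Z)-4-(tert-butyldimethylsilyloxy)-3-iodobut-2-enal
Conditions: MnO2, CH2Cl2, rt
Reagents that add atoms: none
Why: Neutral MnO2 oxidation of an allylic alcohol should give the enal without touching the C–I bond or the alkene geometry.

**Step 4**
Reactants: 5 (Z)-4-(tert-butyldimethylsilyloxy)-3-iodobut-2-enal
Product: 6 (2E,4Z)-6-(tert-butyldimethylsilyloxy)-5-iodohexa-2,4-dienal
Conditions: Ph3P=CHCHO, toluene, 40 °C
Reagents that add atoms: (triphenylphosphoranylidene)acetaldehyde, O=CC=P(c1ccccc1)(c1ccccc1)c1ccccc1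
Why: Wittig olefination with the stabilised formyl ylide adds C7 and C8 and should give the E-C6=C7 alkene.

**Step 5**
Reactants: 7 methyl 3-methylbut-2-enoate
Product: 8 1-methoxy-3-methyl-1-(trimethylsilyloxy)buta-1,3-diene
Conditions: LDA, THF, −78 °C; TMSCl
Reagents that add atoms: chlorotrimethylsilane, C[Si](C)(C)Cl
Why: Kinetic γ-deprotonation of the senecioate and O-silylation (silyl dienolate formation) give the C2–C1–C10(C14)–C9 donor, and its ketene acetal geometry is of no consequence.

**Step 6**
Reactants: 6 (2E,4Z)-6-(tert-butyldimethylsilyloxy)-5-iodohexa-2,4-dienal; 8 1-methoxy-3-methyl-1-(trimethylsilyloxy)buta-1,3-diene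
Product: 9 (6R)-6-[(1E,3Z)-5-(tert-butyldimethylsilyloxy)-4-iodopenta-1,3-dienyl]-4-methyl-5,6-dihydro-2H-pyran-2-one
Conditions: Cu(OTf)2 (10 mol %), (R)-Tol-BINAP (11 mol %), Bu4N[Ph3SiF2] (20 mol %), THF, −78 °C → rt
Reagents that add atoms: none
Why: In this catalytic asymmetric vinylogous Mukaiyama aldol addition the chiral Cu(I) dienolate attacks one face of aldehyde C8 through its γ-carbon C9 (sets 8R), and only the Z δ-oxido enoate can lactonise, so the ring locks the 1(10)Z alkene.

**Step 7**
Reactants: 9 the dihydropyranone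
Product: 10 (6R)-6-[(1E,3Z)-5-(tert-butyldimethylsilyloxy)-4-iodopenta-1,3-dienyl]-4-methyl-5,6-dihydro-2H-pyran-2-ol (anomeric mixture)
Conditions: DIBAL-H (1.1 equiv), CH2Cl2, −78 °C
Reagents that add atoms: none
Why: Partial 1,2-reduction of the lactone with DIBAL-H stops at the aluminium lactolate at low temperature and spares the vinyl iodide and the silyl ether.

**Step 8**
Reactants: 10 the lactol
Product: 11 (3Z,6R,7E,9Z)-11-(tert-butyldimethylsilyloxy)-10-iodo-4-methylundeca-1,3,7,9-tetraen-6-ol
Conditions: MePPh3Br, KOt-Bu, THF, 0 °C; then 10, −78 → 0 °C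
Reagents that add atoms: methyltriphenylphosphonium bromide, C[P+](c1ccccc1)(c1ccccc1)c1ccccc1.[Br-]
Why: Wittig methylenation of the open hydroxy-enal form of the lactol adds C3, removes the temporary ring and keeps the Z alkene, because olefination should outrun enal isomerisation.

**Step 9**
Reactants: 11 the tetraenol
Product: 12 the C8 triethylsilyl ether of 11
Conditions: TESCl, imidazole, CH2Cl2, 0 °C
Reagents that add atoms: chlorotriethylsilane, CC[Si](Cl)(CC)CC
Why: Standard O-silylation, with TES chosen because it can later be removed in the presence of the primary TBS ether.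

**Step 10**
Reactants: 12 the TES ether
Product: 14 (3Z,6R,7E,9Z)-11-(tert-butyldimethylsilyloxy)-10-iodo-4-methyl-6-(triethylsilyloxy)undeca-3,7,9-trien-1-ol, via B-alkyl-9-BBN adduct 13 (not isolated)
Conditions: 9-BBN, THF, 0 °C → rt; H2O2, aq NaOH, 0 °C
Reagents that add atoms: hydrogen peroxide, OO; 9-BBN, B1C2CCCC1CCC2 (atoms kept only in 13)
Why: In this hydroboration–oxidation 9-BBN adds anti-Markovnikov to the only monosubstituted alkene (boron on C3), much faster than to the trisubstituted C1=C10 alkene or the internal iododiene.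

**Step 11**
Reactants: 14 the primary alcohol
Product: 15 (3Z,6R,7E,9Z)-11-(tert-butyldimethylsilyloxy)-10-iodo-4-methyl-6-(triethylsilyloxy)undeca-3,7,9-trienal
Conditions: Dess–Martin periodinane, CH2Cl2, 0 °C, used at once
Reagents that add atoms: none
Why: Dess–Martin oxidation is base-free, so the β,γ-unsaturated aldehyde should form without migration of the Z alkene into conjugation.

**Step 12**
Reactants: 15 the iodo-aldehyde
Product: 16 (1S,2Z,4E,6R,8Z)-2-[(tert-butyldimethylsilyloxy)methyl]-8-methyl-6-(triethylsilyloxy)cyclodeca-2,4,8-trien-1-ol (3β-OH, 8β-OTES, 4Z,6E,1(10)Z)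
Conditions: CrCl2 (6 equiv), the enantiomer of the 4-isopropyloxazoline–sulfonamide ligand that gives 16, Et3N, NiCl2 (5 mol %), THF, rt, slow addition of 15 (2 mM)
Reagents that add atoms: none
Why: In this Nozaki–Hiyama–Kishi macrocyclisation Ni inserts into C4–I with retention of 4Z, the vinylchromium(III) species adds to the aldehyde under neutral conditions that neither enolise it nor harm the silyl ethers, the Z arrangement of C3 and C6 on C4=C5 brings the chain ends together, and the chiral ligand on Cr selects the aldehyde face that gives 3S.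

**Step 13**
Reactants: 16 the ten-membered trienol; 17 2-bromoacrylic acid
Product: 18 3β-hydroxy-8β-(triethylsilyloxy)-15-(tert-butyldimethylsilyloxy)germacra-1(10)Z,4Z,11(13)-trien-6α,12-olide (H-6β, H-7α)
Conditions: Pd(OAc)2 (10 mol %), P(2-furyl)3 (20 mol %), Ag2CO3 (1.5 equiv), MeCN, 50 °C, slow addition of 17
Reagents that add atoms: none
Why: Pd(0) inserts into the C–Br bond of the silver 2-bromoacrylate, the α-carboxyvinyl-Pd(II) species adds syn across the strained E-C6=C7 bond with carbon going to the diene terminus C7 and Pd to C6, where it becomes an η3-allyl over C6–C5–C4, and the carboxylate held on the same Pd then forms O–C6 by inner-sphere reductive elimination, which returns Pd(0). The closest known reaction type is the Larock heteroannulation of 1,3-dienes by aryl or vinylic halides that carry an OH, NHR or CO2H group. The one ring closed is the γ-lactone (O, C6, C7, C11, C12), overall a [3+2] annulation whose closing event is contraction of a six-membered oxapalladacycle, that is a 5-exo attack of O on allyl terminus C6 rather than a 7-endo attack on C4. Because rotation about C6–C7 is blocked in the ten-membered ring, both bonds form on the same face, and suprafacial addition to an E-alkene gives the trans lactone (H6 and H7 anti), just as Z-configured cyclic dienes give cis-fused products. The face is chosen by C8: the E-alkene stands perpendicular to the ring so that only its outer face is open, and the reactive conformer has C9 anti, the C8–OTES bond in the alkene plane (inside) and H8 outside, which leaves C7 unhindered and leads to 6R,7S. Regio- and chemoselectivity rest on four points: C7 is the less substituted diene terminus (C4 is fully substituted), the E-alkene releases strain whereas the isolated trisubstituted C1=C10 alkene does not, C3 stays anti on the allyl so that 4Z is kept, and no allylic ester is present (only a free OH and silyl ethers) for Pd(0) to ionise, while 50 °C stays below the range of Cope and 1,5-H shifts of the triene.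

**Step 14**
Reactants: 18 the hydroxy lactone
Product: 19 3β-acetoxy-8β-(triethylsilyloxy)-15-(tert-butyldimethylsilyloxy)germacra-1(10)Z,4Z,11(13)-trien-6α,12-olide
Conditions: Ac2O, pyridine, DMAP (cat.), CH2Cl2, 0 °C
Reagents that add atoms: acetic anhydride, CC(=O)OC(C)=O
Why: DMAP-catalysed acylation of the only free hydroxyl proceeds with retention at C3 and is placed after the Pd step so that no allylic acetate meets Pd(0).

**Step 15**
Reactants: 19 the acetate
Product: 20 3β-acetoxy-8β-hydroxy-15-(tert-butyldimethylsilyloxy)germacra-1(10)Z,4Z,11(13)-trien-6α,12-olide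
Conditions: PPTS (cat.), MeOH/CH2Cl2, 0 °C
Reagents that add atoms: none
Why: Mild acid-catalysed methanolysis cleaves the labile TES ether selectively over the TBS ether and is done before the acid-sensitive epoxide exists.

**Step 16**
Reactants: 20 the 8β-alcohol
Product: 21 3β-acetoxy-1β,10β-epoxy-8β-hydroxy-15-(tert-butyldimethylsilyloxy)germacra-4Z,11(13)-dien-6α,12-olide
Conditions: VO(acac)2 (5 mol %), t-BuOOH, CH2Cl2, 0 °C → rt
Reagents that add atoms: tert-butyl hydroperoxide, CC(C)(C)OO
Why: In this vanadium-catalysed hydroxyl-directed epoxidation of a homoallylic alcohol the vanadate ester of the outward-pointing 8β-OH can reach only the alkene face on which C8–O lies, which sets 1R,10S (oxygen cis to O8, ring bonds cis from the Z alkene), while the electron-poor C11=C13 and the remote, acyloxy-flanked C4=C5 alkenes stay untouched.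

**Step 17**
Reactants: 21 the epoxy alcohol; 22 angelic acid
Product: 24 3β-acetoxy-8β-angeloyloxy-1β,10β-epoxy-15-(tert-butyldimethylsilyloxy)germacra-4Z,11(13)-dien-6α,12-olide, via angelic trichlorobenzoic mixed anhydride 23 (not isolated)
Conditions: 22, 2,4,6-trichlorobenzoyl chloride, Et3N, toluene, rt, salts filtered off; then 21, 75 °C
Reagents that add atoms: 2,4,6-trichlorobenzoyl chloride, O=C(Cl)c1c(Cl)cc(Cl)cc1Cl (atoms kept only in 23)
Why: Yamaguchi-type mixed-anhydride esterification without a nucleophilic catalyst is the established non-isomerising way to angeloylate hindered secondary alcohols, and it acylates O8 with retention at C8 and keeps the Z alkene of the acid.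

**Step 18**
Reactants: 24 the silyl ether
Product: 25 target, (1R,3S,6R,7R,8R,10S)-3-acetoxy-8-angeloyloxy-1,10-epoxy-15-hydroxygermacra-4Z,11(13)-dien-12,6-olide
Conditions: TBAF/AcOH (1:1), THF, 0 °C → rt
Reagents that add atoms: none
Why: Fluoride-induced Si–O cleavage buffered with acetic acid should avoid acetyl migration from O3 to O15, epoxide opening and conjugate addition to the α-methylene lactone.

**Compound list**
1 | but-2-yne-1,4-diol | OCC#CCO | starting material
2 | 4-(tert-butyldimethylsilyloxy)but-2-yn-1-ol | CC(C)(C)[Si](C)(C)OCC#CCO | intermediate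
3 | sodium cyclic vinylalanate (O6–Al–C4 chelate) | [Na+].COCCO[Al-]1(OCCOC)OCC=C1CO[Si](C)(C)C(C)(C)C | intermediate (not isolated)
4 | (Z)-4-(tert-butyldimethylsilyloxy)-3-iodobut-2-en-1-ol | OC/C=C(/CO[Si](C)(C)C(C)(C)C)I | intermediate
5 | (Z)-4-(tert-butyldimethylsilyloxy)-3-iodobut-2-enal | O=C/C=C(/CO[Si](C)(C)C(C)(C)C)I | intermediate
6 | (2E,4Z)-6-(tert-butyldimethylsilyloxy)-5-iodohexa-2,4-dienal | O=C/C=C/C=C(/CO[Si](C)(C)C(C)(C)C)I | intermediate
7 | methyl 3-methylbut-2-enoate | COC(=O)C=C(C)C | starting material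
8 | 1-methoxy-3-methyl-1-(trimethylsilyloxy)buta-1,3-diene (ketene acetal geometry undefined) | C=C(C)C=C(OC)O[Si](C)(C)C | intermediate
9 | (6R)-6-[(1E,3Z)-5-(TBSO)-4-iodopenta-1,3-dienyl]-4-methyl-5,6-dihydro-2H-pyran-2-one | O=C1C=C(C)C[C@@H](O1)/C=C/C=C(/CO[Si](C)(C)C(C)(C)C)I | intermediate
10 | corresponding lactol (anomeric mixture) | OC1C=C(C)C[C@@H](O1)/C=C/C=C(/CO[Si](C)(C)C(C)(C)C)I | intermediate
11 | (3Z,6R,7E,9Z)-11-(TBSO)-10-iodo-4-methylundeca-1,3,7,9-tetraen-6-ol | C=C/C=C(/C)C[C@@H](O)/C=C/C=C(/CO[Si](C)(C)C(C)(C)C)I | intermediate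
12 | TES ether of 11 | C=C/C=C(/C)C[C@@H](O[Si](CC)(CC)CC)/C=C/C=C(/CO[Si](C)(C)C(C)(C)C)I | intermediate
13 | B-alkyl-9-BBN adduct (boron on C3) | B1(C2CCCC1CCC2)CC/C=C(/C)C[C@@H](O[Si](CC)(CC)CC)/C=C/C=C(/CO[Si](C)(C)C(C)(C)C)I | intermediate (not isolated)
14 | (3Z,6R,7E,9Z)-11-(TBSO)-10-iodo-4-methyl-6-(TESO)undeca-3,7,9-trien-1-ol | OCC/C=C(/C)C[C@@H](O[Si](CC)(CC)CC)/C=C/C=C(/CO[Si](C)(C)C(C)(C)C)I | intermediate
15 | corresponding trienal | O=CC/C=C(/C)C[C@@H](O[Si](CC)(CC)CC)/C=C/C=C(/CO[Si](C)(C)C(C)(C)C)I | intermediate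
16 | (1S,2Z,4E,6R,8Z)-2-[(TBSO)methyl]-8-methyl-6-(TESO)cyclodeca-2,4,8-trien-1-ol | O[C@H]1C/C=C(/C)C[C@@H](O[Si](CC)(CC)CC)/C=C/C=C1/CO[Si](C)(C)C(C)(C)C | intermediate
17 | 2-bromoacrylic acid | OC(=O)C(Br)=C | starting material
18 | 3β-hydroxy-8β-TESO-15-TBSO-germacra-1(10)Z,4Z,11(13)-trien-6α,12-olide | C=C1C(=O)O[C@@H]2/C=C(/CO[Si](C)(C)C(C)(C)C)[C@@H](O)C/C=C(/C)C[C@@H](O[Si](CC)(CC)CC)[C@@H]12 | intermediate
19 | 3β-acetate of 18 | C=C1C(=O)O[C@@H]2/C=C(/CO[Si](C)(C)C(C)(C)C)[C@@H](OC(C)=O)C/C=C(/C)C[C@@H](O[Si](CC)(CC)CC)[C@@H]12 | intermediate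
20 | 3β-acetoxy-8β-hydroxy-15-TBSO-germacra-1(10)Z,4Z,11(13)-trien-6α,12-olide | C=C1C(=O)O[C@@H]2/C=C(/CO[Si](C)(C)C(C)(C)C)[C@@H](OC(C)=O)C/C=C(/C)C[C@@H](O)[C@@H]12 | intermediate
21 | 1β,10β-epoxide of 20 | C=C1C(=O)O[C@@H]2/C=C(/CO[Si](C)(C)C(C)(C)C)[C@@H](OC(C)=O)C[C@H]3O[C@@]3(C)C[C@@H](O)[C@@H]12 | intermediate
22 | angelic acid, (Z)-2-methylbut-2-enoic acid | C/C=C(/C)C(=O)O | starting material
23 | angelic 2,4,6-trichlorobenzoic anhydride | C/C=C(/C)C(=O)OC(=O)c1c(Cl)cc(Cl)cc1Cl | intermediate (not isolated)
24 | 8β-angelate of 21 (15-O-TBS target) | C=C1C(=O)O[C@@H]2/C=C(/CO[Si](C)(C)C(C)(C)C)[C@@H](OC(C)=O)C[C@H]3O[C@@]3(C)C[C@@H](OC(=O)/C(C)=C\C)[C@@H]12 | intermediate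
25 | CNP0162483.1 | C=C1C(=O)O[C@@H]2/C=C(/CO)[C@@H](OC(C)=O)C[C@H]3O[C@@]3(C)C[C@@H](OC(=O)/C(C)=C\C)[C@@H]12 | target

**Step count and risks**
Total step count: 18. Longest linear sequence: 17 (steps 1–4 and 6–18).

The three steps most likely to fail:

**Step 13.** What may go wrong:
- attack on the wrong face of the E-alkene;
- β-hydride loss at the allyl-Pd stage in place of C–O closure;
- thermal rearrangement of the strained triene before it is consumed.

The fallback sets out from 16 and returns at 18. It replaces the Pd cycle by a radical–polar annulation at a lower oxidation level. Mn(OAc)3-mediated carbolactonisation of 16 with potassium methyl malonate in AcOH at rt would proceed in three events: the malonyl radical adds to C7, the allyl radical is oxidised, and the free carboxyl closes on C6. This would give the α-methoxycarbonyl lactone F1. Saponification with LiOH and re-acidification would give the α-carboxy lactone F2. Decarboxylative Mannich methylenation (aq HCHO, Et2NH, NaOAc/AcOH) would then give 18.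

**Step 12.** What may go wrong:
- intermolecular coupling (oligomerisation) because of the ring strain;
- drift of the β,γ-unsaturated aldehyde into conjugation during the slow addition;
- poor facial selectivity at C3.

The fallback sets out from 15 and returns at 16. It makes C3–C4 by acyl substitution and sets C3 by reduction:
- Pinnick oxidation gives the carboxylic acid F3.
- Coupling with MeNH(OMe)·HCl (EDC) gives the Weinreb amide F4.
- Iodine–magnesium exchange (i-PrMgCl·LiCl, −40 °C, high dilution) with intramolecular acylation gives the ten-membered cross-conjugated dienone F5.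
- Corey–Bakshi–Shibata reduction with (R)-Me-CBS and catecholborane gives 16.

**Step 16.** What may go wrong: poor facial selectivity, if the vanadate cannot reach the alkene across the ring, and slow turnover.

The fallback sets out from 20 and returns at 24. It exchanges substrate direction for reagent control. Angeloylation of 20 with mixed anhydride 23 would come first and give the triene diester F6. Shi epoxidation (fructose-derived ketone of the series matched to the β face, Oxone, buffered MeCN/H2O, 0 °C) of its only electron-rich alkene, C1=C10, would then give 24.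

**Further compounds**
F1 | step 13 | 11-methoxycarbonyl-3β-hydroxy-8β-TESO-15-TBSO-13-norgermacra-1(10)Z,4Z-dien-6α,12-olide (C11 epimers) | COC(=O)C1C(=O)O[C@@H]2/C=C(/CO[Si](C)(C)C(C)(C)C)[C@@H](O)C/C=C(/C)C[C@@H](O[Si](CC)(CC)CC)[C@@H]12
F2 | step 13 | corresponding 11-carboxylic acid | OC(=O)C1C(=O)O[C@@H]2/C=C(/CO[Si](C)(C)C(C)(C)C)[C@@H](O)C/C=C(/C)C[C@@H](O[Si](CC)(CC)CC)[C@@H]12
F3 | step 12 | (3Z,6R,7E,9Z)-11-(TBSO)-10-iodo-4-methyl-6-(TESO)undeca-3,7,9-trienoic acid | OC(=O)C/C=C(/C)C[C@@H](O[Si](CC)(CC)CC)/C=C/C=C(/CO[Si](C)(C)C(C)(C)C)I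
F4 | step 12 | N-methoxy-N-methylamide of F3 | CON(C)C(=O)C/C=C(/C)C[C@@H](O[Si](CC)(CC)CC)/C=C/C=C(/CO[Si](C)(C)C(C)(C)C)I
F5 | step 12 | (2Z,4E,6R,8Z)-2-[(TBSO)methyl]-8-methyl-6-(TESO)cyclodeca-2,4,8-trien-1-one | O=C1C/C=C(/C)C[C@@H](O[Si](CC)(CC)CC)/C=C/C=C1/CO[Si](C)(C)C(C)(C)C
F6 | step 16 | 3β-acetoxy-8β-angeloyloxy-15-TBSO-germacra-1(10)Z,4Z,11(13)-trien-6α,12-olide | C=C1C(=O)O[C@@H]2/C=C(/CO[Si](C)(C)C(C)(C)C)[C@@H](OC(C)=O)C/C=C(/C)C[C@@H](OC(=O)/C(C)=C\C)[C@@H]12
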